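Compare where the target stops in the two earlier runs with what each run charged.

| flask | starting material | solid reagent | remark | time |
|---|---|---|---|---|
| south | 0.80 M | 0.53 equiv | run made earlier |  |
| north-west | 0.80 M | 0.79 equiv | run made earlier |  |
| flask | 0.80 M | 1.05 equiv |  | 40 min |

- south (time / min: target / %): 4.00: 0.4; 12.0: 3.6; 20.0: 3.0; 30.0: 3.1
- north-west (time / min: target / %): 8.00: 4.2; 15.0: 7.2; 25.0: 7.1; 30.0: 7.4

(each reading ± 0.3 percentage points)

- as a solid, counted per litre of solution: solid reagent
- at the start none of the solid reagent is in solution
- the reaction counts as stopped when no species that holds the starting material changes by six tenths of a point or more over the second half of the time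

1. at 40 min, what has stopped the reaction, if anything has (for what has run out or reacted, a solid counts together with what of it has only dissolved) (it is still moving / all of the starting material has reacted / the partner has run out first / forward and back rates have come level)
2. how much target there is at 40 min, in percent of the starting material charged

The target stays a small correction to the starting material, 3.1 % and 7.4 % at 30.0 min, so reckon it against the solid reagent. Its first level reading comes later in the north-west run, at 15.0 min against 12.0 min. A plateau that rises with the solid charge, at 3.1 % target from 0.53 equiv of solid reagent in the south run, reads as partner lost to something other than target, so this reckoning expects partner to run out first.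

Divide target by equivalents of solid reagent: the south run gives 0.0585, the north-west run 0.0937. This capture share says how much of the charged reagent ends as target. One constant share is not enough, since the north-west share is higher by a factor 1.60, with a scatter of 0.3 percentage points per reading. A straight line through both gives the flask a share of 0.129, hence 13.5 % target.

The forecast says 12 % and forward and back rates have come level: “That points to an equilibrium rather than exhaustion.” This reckoning stands higher and parts from it on the end.

The flask gives 13.8 % at 40 min, and the end is: the partner has run out first, with c partner at 5.89 × 10⁻⁶ M, solid reagent at 0 % and starting material at 86.2 %.

    starting material + partner + target → 2 target (k = 0.0280 /M²/s)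
    starting material + partner → target (k = 1.20 × 10⁻⁴ /M/s)
    partner → decomposed reagent (k = 0.00340 /s)
    2 partner → homo dimer (k = 0.00350 /M/s)
    solid reagent ⇌ partner, rate k5*(cs5 - [partner]) while solid is left; crystals form when [partner] > cs5 (solubility = 0.390 M, k = 0.00920 /s)

In this flask partner has a half-life of 3.4 min by its loss to decomposed reagent alone, against 120 min by the conversion of starting material + partner into target alone, concentrations as charged. Net turnover reaches 64.8 % for that loss against 12.0 % for the making of 2 target, and the flask's capture share comes to 0.131. For the neighbour flask with 0.420 equiv of solid reagent, the same line gives 1.83 % target, and that flask holds 2.23 %.

The data stem from a simulated flask for an exercise.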